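Everything rests on disconnecting both C5 substituents of the carbocyclic dienone ring (benzofuran numbering) at once: C5 carries one methoxy and one allyl group beside the C6 ketone, a pairing that a single molecule of allyl methyl ether can hand to a carbene centred on C5. In one operation Rh2(DOSP)4 turns the C5 diazo group into a carbene, the ether oxygen adds, and a dearomatising [2,3]-shift creates the C5–O and C5–C bonds, the quaternary stereocentre and the 2,4-dienone, as the last step under neutral conditions. The precursor is the (2S,3S)-5-diazo-6-oxo dihydrobenzofuran (an ortho-quinone diazide), made from the trans 6-hydroxy-dihydrobenzofuran whose two centres are set by one hydrogenation with dynamic kinetic resolution.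

Key step: step 8

Remark: 1-(3,4,5-trimethoxyphenyl)propan-1-one is taken as a catalogue compound; ring atoms are numbered as in benzofuran (O1, C2, C3, C3a, C4 to C7, C7a).

Step 1
Reactants: 1 4-bromo-3-fluorophenol
Product: 2 4-(benzyloxy)-1-bromo-2-fluorobenzene
Conditions: BnBr, K2CO3, DMF, 25 °C
Reagents that add atoms: benzyl bromide, BrCc1ccccc1
Why: Williamson ether synthesis at the only acidic site gives a benzyl ether that masks the future C6 oxygen through the basic steps and can later be removed by hydrogenolysis without touching the methyl ethers.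

Step 2
Reactants: 2 4-(benzyloxy)-1-bromo-2-fluorobenzene; 3 1-(3,4,5-trimethoxyphenyl)propan-1-one
Product: 4 rac-2-[4-(benzyloxy)-2-fluorophenyl]-1-(3,4,5-trimethoxyphenyl)propan-1-one
Conditions: Pd2(dba)3 (1 mol%), Xantphos (2.5 mol%), NaOtBu, toluene, 80 °C
Reagents that add atoms: none
Why: Palladium-catalysed α-arylation of the ketone enolate (Buchwald–Hartwig type) forms the future C3–C3a bond at the C–Br site only, the C–F bond being inert, and a racemic product is acceptable because the α-centre is equilibrated in the next step.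

Step 3
Reactants: 4 rac-2-[4-(benzyloxy)-2-fluorophenyl]-1-(3,4,5-trimethoxyphenyl)propan-1-one
Product: 5 (1S,2S)-2-[4-(benzyloxy)-2-fluorophenyl]-1-(3,4,5-trimethoxyphenyl)propan-1-ol
Conditions: H2 (10 atm), RuCl2[(R)-xylbinap][(R)-daipen] (0.5 mol%), KOtBu (20 mol%), iPrOH, 25 °C
Reagents that add atoms: none
Why: Noyori asymmetric hydrogenation with dynamic kinetic resolution, in which KOtBu racemises the α-aryl centre through the enolate while RuCl2[(R)-xylbinap][(R)-daipen] reduces only the matched (2S)-ketone, the catalyst fixing the carbinol as 1S (antipode chosen by analogy with aryl alkyl ketones) and Felkin–Anh control giving the like (1S,2S) pair that corresponds to the 2,3-trans ring.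

Step 4
Reactants: 5 (1S,2S)-2-[4-(benzyloxy)-2-fluorophenyl]-1-(3,4,5-trimethoxyphenyl)propan-1-ol
Product: 6 (2S,3S)-6-(benzyloxy)-3-methyl-2-(3,4,5-trimethoxyphenyl)-2,3-dihydrobenzofuran
Conditions: KOtBu, THF–DMPU, 65 °C
Reagents that add atoms: none
Why: Intramolecular nucleophilic aromatic substitution of fluoride by the potassium alkoxide closes the five-membered ether ring through the O1–C7a bond, and since only the aryl–oxygen bond is made both stereocentres are carried over unchanged as trans-(2S,3S).

Step 5
Reactants: 6 (2S,3S)-6-(benzyloxy)-3-methyl-2-(3,4,5-trimethoxyphenyl)-2,3-dihydrobenzofuran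
Product: 7 (2S,3S)-3-methyl-2-(3,4,5-trimethoxyphenyl)-2,3-dihydrobenzofuran-6-ol
Conditions: H2 (1 atm), Pd/C, EtOAc, 25 °C
Reagents that add atoms: none
Why: Catalytic hydrogenolysis should cleave the O-benzyl ether much faster than the ring C2–O bond or the methyl ethers, so stopping after one equivalent of hydrogen should free the C6 phenol alone.

Step 6
Reactants: 7 (2S,3S)-3-methyl-2-(3,4,5-trimethoxyphenyl)-2,3-dihydrobenzofuran-6-ol
Product: 9 (2S,3S)-5-amino-3-methyl-2-(3,4,5-trimethoxyphenyl)-2,3-dihydrobenzofuran-6-ol, via 5-arylazo phenol 8 (not isolated)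
Conditions: 4-diazoniobenzenesulfonate (from sulfanilic acid, NaNO2, aq HCl, 0 °C), Na2CO3, THF–H2O, 0 °C; then Na2S2O4, 40 °C
Reagents that add atoms: 4-diazoniobenzenesulfonate, [O-]S(=O)(=O)c1ccc(cc1)[N+]#N (its terminal nitrogen, which stems from sodium nitrite, [Na+].[O-]N=O, stays as the amino nitrogen)
Why: Azo coupling of the phenolate should take place at C5, which is ortho to the phenoxide, para to O1 and less crowded than C7 (the para position C3a is blocked), and dithionite then cleaves the N=N bond reductively to leave the ortho-aminophenol, to be used at once under exclusion of air.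

Step 7
Reactants: 9 (2S,3S)-5-amino-3-methyl-2-(3,4,5-trimethoxyphenyl)-2,3-dihydrobenzofuran-6-ol
Product: 10 (2S,3S)-5-diazo-3-methyl-2-(3,4,5-trimethoxyphenyl)-3,5-dihydrobenzofuran-6(2H)-one (ortho-quinone diazide)
Conditions: isoamyl nitrite, AcOH (cat.), THF, −10 → 0 °C, dark
Reagents that add atoms: isoamyl nitrite, CC(C)CCON=O
Why: Diazotisation of the aromatic amine followed by loss of the phenolic proton gives the neutral ortho-quinone diazide (a diazonium phenolate), the classical outcome for 2-aminophenols, and the organic nitrite keeps the benzylic ether away from mineral acid.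

Step 8
Reactants: 10 (2S,3S)-5-diazo-3-methyl-2-(3,4,5-trimethoxyphenyl)-3,5-dihydrobenzofuran-6(2H)-one; 11 allyl methyl ether
Product: 13 (2S,3S,5R)-5-allyl-5-methoxy-3-methyl-2-(3,4,5-trimethoxyphenyl)-3,5-dihydrobenzofuran-6(2H)-one (the target), via oxonium ylide 12 (not isolated)
Conditions: Rh2(DOSP)4 (2 mol%), 11 as solvent, slow addition of 10 in PhCF3, 0 → 25 °C, dark
Reagents that add atoms: none
Why: Proposed new method: Rh2(DOSP)4 expels N2 from 10 to give an electrophilic rhodium-bound carbene at C5, the oxygen of 11 adds to it to form oxonium ylide 12 with the negative charge on the C6 oxygen, and a concerted five-centre [2,3]-sigmatropic shift joins the allyl terminus to C5 as the O–CH2 bond breaks, so that C5 keeps the methoxy oxygen, gains the allyl group and the aromatic ring becomes the 2,4-dienone. The closest known reaction types are rhodium-catalysed oxonium ylide formation and [2,3]-rearrangement of α-diazocarbonyl compounds with allyl ethers and Doyle–Kirmse reactions of quinone diazides with allyl sulfides, whereas the dearomatising case with an ortho-quinone diazide and a simple allyl ether has no direct precedent. No ring is closed, and two skeletal bonds (C5–O and C5–C) are formed. C5 is the only new stereocentre, and because C2 and C3 are too remote to bias it, its configuration must be imposed by the chiral carboxylate ligands on a rhodium-associated ylide, the catalyst antipode that favours 5R being selected by experiment and any 5S product removed as a diastereomer. The step needs O-attack and [2,3]-shift to win over cyclopropanation of the allyl double bond, allyl transfer to the C6 oxygen and Wolff ring contraction, which the ether used as solvent, the slow addition of 10 and the electrophilic carbene should favour. Neutral conditions at or below 25 °C in the dark protect both the diazide and the rearrangement-prone dienone, which is formed only in this last step.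

Compound list
1 | 4-bromo-3-fluorophenol | Oc1ccc(Br)c(F)c1 | starting material
2 | 4-(benzyloxy)-1-bromo-2-fluorobenzene | Fc1cc(OCc2ccccc2)ccc1Br | intermediate
3 | 1-(3,4,5-trimethoxyphenyl)propan-1-one | CCC(=O)c1cc(OC)c(OC)c(OC)c1 | starting material
4 | rac-2-[4-(benzyloxy)-2-fluorophenyl]-1-(3,4,5-trimethoxyphenyl)propan-1-one | CC(C(=O)c1cc(OC)c(OC)c(OC)c1)c1ccc(OCc2ccccc2)cc1F | intermediate
5 | (1S,2S)-2-[4-(benzyloxy)-2-fluorophenyl]-1-(3,4,5-trimethoxyphenyl)propan-1-ol | C[C@@H](c1ccc(OCc2ccccc2)cc1F)[C@H](O)c1cc(OC)c(OC)c(OC)c1 | intermediate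
6 | (2S,3S)-6-(benzyloxy)-3-methyl-2-(3,4,5-trimethoxyphenyl)-2,3-dihydrobenzofuran | c1ccccc1COc1ccc2c(c1)O[C@H](c1cc(OC)c(OC)c(OC)c1)[C@H]2C | intermediate
7 | (2S,3S)-3-methyl-2-(3,4,5-trimethoxyphenyl)-2,3-dihydrobenzofuran-6-ol | Oc1ccc2c(c1)O[C@H](c1cc(OC)c(OC)c(OC)c1)[C@H]2C | intermediate
8 | sodium 4-{(E)-[(2S,3S)-6-hydroxy-3-methyl-2-(3,4,5-trimethoxyphenyl)-2,3-dihydrobenzofuran-5-yl]diazenyl}benzenesulfonate (5-arylazo phenol) | [Na+].[O-]S(=O)(=O)c1ccc(cc1)/N=N/c1cc2c(cc1O)O[C@H](c1cc(OC)c(OC)c(OC)c1)[C@H]2C | intermediate (not isolated)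
9 | (2S,3S)-5-amino-3-methyl-2-(3,4,5-trimethoxyphenyl)-2,3-dihydrobenzofuran-6-ol | Nc1cc2c(cc1O)O[C@H](c1cc(OC)c(OC)c(OC)c1)[C@H]2C | intermediate
10 | (2S,3S)-5-diazo-3-methyl-2-(3,4,5-trimethoxyphenyl)-3,5-dihydrobenzofuran-6(2H)-one | [N-]=[N+]=C1C=C2C(=CC1=O)O[C@H](c1cc(OC)c(OC)c(OC)c1)[C@H]2C | intermediate
11 | allyl methyl ether (3-methoxyprop-1-ene) | C=CCOC | starting material
12 | oxonium ylide: (2S,3S)-5-[allyl(methyl)oxonio]-3-methyl-2-(3,4,5-trimethoxyphenyl)-2,3-dihydrobenzofuran-6-olate | C=CC[O+](C)c1cc2c(cc1[O-])O[C@H](c1cc(OC)c(OC)c(OC)c1)[C@H]2C | intermediate (not isolated)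
13 | (2S,3S,5R)-5-allyl-5-methoxy-3-methyl-2-(3,4,5-trimethoxyphenyl)-3,5-dihydrobenzofuran-6(2H)-one | C=CC[C@@]1(OC)C=C2C(=CC1=O)O[C@H](c1cc(OC)c(OC)c(OC)c1)[C@H]2C | target

Total step count: 8. Longest linear sequence: 8 steps (1 to 13).

Steps most likely to fail

Step 8. The carbene may add to the allyl double bond, the ylide may re-aromatise by passing its allyl group to the C6 oxygen, or the shift may occur with poor face selectivity at C5. The fallback uses known chemistry, sets out from 7 and comes back at 13. IBX (DMF, 25 °C) would oxidise 7 at the free ortho position C5 to (2S,3S)-3-methyl-2-(3,4,5-trimethoxyphenyl)-2,3-dihydrobenzofuran-5,6-dione F1. Barbier allylation (indium powder, allyl bromide, THF–H2O) should add to the C5 carbonyl, the C6 carbonyl being deactivated as a vinylogous ester through O1, to give (2S,3S)-5-allyl-5-hydroxy-3-methyl-2-(3,4,5-trimethoxyphenyl)-3,5-dihydrobenzofuran-6(2H)-one F2 as both C5 epimers. O-Methylation (MeI, Ag2O) and chromatography would then deliver 13 and set aside the (2S,3S,5S)-5-allyl-5-methoxy-3-methyl-2-(3,4,5-trimethoxyphenyl)-3,5-dihydrobenzofuran-6(2H)-one F3.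

Step 4. Displacement of fluoride on a ring without electron-withdrawing groups may be slow, giving the hot alkoxide time to degrade. The fallback sets out from 3 and comes back at 6. 4-(Benzyloxy)-1-bromo-2-chlorobenzene F4 (from commercial 4-bromo-3-chlorophenol under the conditions of step 1) would be coupled with 3 as in step 2 to rac-2-[4-(benzyloxy)-2-chlorophenyl]-1-(3,4,5-trimethoxyphenyl)propan-1-one F5. Hydrogenation as in step 3 would give (1S,2S)-2-[4-(benzyloxy)-2-chlorophenyl]-1-(3,4,5-trimethoxyphenyl)propan-1-ol F6. The ring would then be closed by palladium-catalysed intramolecular C–O coupling (Pd(OAc)2, 2-(di-tert-butylphosphino)-1,1'-binaphthyl, Cs2CO3, toluene, 80 °C), which again leaves both centres untouched and gives 6.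

Step 6. The bulky diazonium ion may couple at C7 or twice, and the aminophenol may be lost by air oxidation during the aqueous reduction. The fallback sets out from 7 and comes back at 9. C-Nitrosation (NaNO2, AcOH–EtOH–H2O, 0 °C), in which the small electrophile should follow the electronic preference for the position para to O1, would give (2S,3S)-3-methyl-5-nitroso-2-(3,4,5-trimethoxyphenyl)-2,3-dihydrobenzofuran-6-ol F7. Hydrogenation (H2, Pd/C, EtOAc) with exclusion of air would then give 9.

Further compounds
F1 | step 8 | (2S,3S)-3-methyl-2-(3,4,5-trimethoxyphenyl)-2,3-dihydrobenzofuran-5,6-dione | O=C1C=C2C(=CC1=O)O[C@H](c1cc(OC)c(OC)c(OC)c1)[C@H]2C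
F2 | step 8 | (2S,3S)-5-allyl-5-hydroxy-3-methyl-2-(3,4,5-trimethoxyphenyl)-3,5-dihydrobenzofuran-6(2H)-one (both C5 epimers) | C=CCC1(O)C=C2C(=CC1=O)O[C@H](c1cc(OC)c(OC)c(OC)c1)[C@H]2C
F3 | step 8 | (2S,3S,5S)-5-allyl-5-methoxy-3-methyl-2-(3,4,5-trimethoxyphenyl)-3,5-dihydrobenzofuran-6(2H)-one | C=CC[C@]1(OC)C=C2C(=CC1=O)O[C@H](c1cc(OC)c(OC)c(OC)c1)[C@H]2C
F4 | step 4 | 4-(benzyloxy)-1-bromo-2-chlorobenzene | Clc1cc(OCc2ccccc2)ccc1Br
F5 | step 4 | rac-2-[4-(benzyloxy)-2-chlorophenyl]-1-(3,4,5-trimethoxyphenyl)propan-1-one | CC(C(=O)c1cc(OC)c(OC)c(OC)c1)c1ccc(OCc2ccccc2)cc1Cl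
F6 | step 4 | (1S,2S)-2-[4-(benzyloxy)-2-chlorophenyl]-1-(3,4,5-trimethoxyphenyl)propan-1-ol | C[C@@H](c1ccc(OCc2ccccc2)cc1Cl)[C@H](O)c1cc(OC)c(OC)c(OC)c1
F7 | step 6 | (2S,3S)-3-methyl-5-nitroso-2-(3,4,5-trimethoxyphenyl)-2,3-dihydrobenzofuran-6-ol | O=Nc1cc2c(cc1O)O[C@H](c1cc(OC)c(OC)c(OC)c1)[C@H]2C
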